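All runs were generated by integration on assumed constants; the scatter is artificial.

Saturday's run held a quarter of the G of Monday's run, yet at 80.0 min they read Z 27.0% and 26.7%. Wednesday's run, with less Q than either, read 27.1% at that time.

| flask | Q | G | D | remark | time |
|---|---|---|---|---|---|
| Saturday's | 0.42 M | 21 mM | 25 mM | run made earlier |  |
| Monday's | 0.42 M | 84 mM | 25 mM | run made earlier |  |
| Wednesday's | 0.21 M | 42 mM | 25 mM | run made earlier |  |
| flask | 0.42 M | 42 mM | 25 mM |  | 80 min |

| run | time / min | Z / % | X / % |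
|---|---|---|---|
| Saturday's | 5.00 | 20.9 | 10.8 |
| Saturday's | 15.0 | 26.4 | 11.3 |
| Saturday's | 25.0 | 26.6 | 11.1 |
| Saturday's | 40.0 | 26.8 | 11.0 |
| Saturday's | 60.0 | 27.1 | 11.0 |
| Saturday's | 80.0 | 27.0 | 10.3 |
| Saturday's | 90.0 | 26.2 | 10.6 |
| Monday's | 5.00 | 27.0 | 10.3 |
| Monday's | 15.0 | 26.8 | 10.9 |
| Monday's | 25.0 | 27.3 | 10.8 |
| Monday's | 40.0 | 26.8 | 11.0 |
| Monday's | 60.0 | 26.4 | 10.4 |
| Monday's | 80.0 | 26.7 | 10.9 |
| Monday's | 90.0 | 27.4 | 10.1 |
| Wednesday's | 20.0 | 26.2 | 10.7 |
| Wednesday's | 40.0 | 26.9 | 11.2 |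
| Wednesday's | 60.0 | 26.2 | 10.9 |
| Wednesday's | 80.0 | 27.1 | 11.1 |
| Wednesday's | 90.0 | 26.9 | 10.9 |

(readings scatter by 0.3 percentage points)

- a reading or a percentage of Z counts all its forms, free or not

- share of Z in Z plus X at 6.0 s
- share of Z in Z plus X at 80 min

So I folded these runs into one dimensionless number, the end share s: summed Z divided by summed Z plus X, taken over their readings at that time, which gave 71.4%. In words, s is the part of the converted Q that stands as Z once the readings have levelled: the selectivity under thermodynamic control. Run by run it read 72.4%, 71.0% and 70.9%. Saturday's readings, with less G than the flask, were level from 15.0 min, so I took s as the flask's share at 80 min.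

Was one number enough? It was not, because Saturday's first reading, at 5.00 min, gives 65.9%, less than s. Saturday's share was therefore still moving at that reading, and s gave me no figure for 6.0 s.

The forecast said 60% at 6.0 s and 71.3% at 80 min, adding that “the range is wide”.

    Q + G ⇌ Z + G, rate k1*[Q]*[G] forward; the back reaction follows from the equilibrium constant (K = 0.430, k = 0.140 M⁻¹ s⁻¹)
    Z + G ⇌ X + G, rate k2*[G]*[Z] forward; the back reaction follows from the equilibrium constant (K = 0.400, k = 0.0240 M⁻¹ s⁻¹)
    J ⇌ Z, rate k3*(cs3 - [Z]) while solid is left; crystals form when [Z] > cs3 (solubility = 0.400 M, k = 0.540 s⁻¹)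
    X ⇌ Q (k = 0.00740 s⁻¹)
    G + D ⇌ L, settled at all times (K = 80.0 M⁻¹)

The flask gave 73.5% at 6.0 s, which is 14 percentage points above the forecast, and 71.4% at 80 min, close to s. With the reaction of X to Q struck out, both ways, the share at 6.0 s came to 99.8%. A further flask, the same but charged with 0.0063 M of D, ended with Z and X together at 37.6%, of which s assigns 26.8% to Z, and its Z stood at 26.8%.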